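**Retrosynthetic overview**
The strategy rests on the C2–C3 bond of the five-membered indolin-3-one ring. It joins the carbonyl carbon C3 to the quaternary C2, which carries N1 and the C3' atoms of two indole rings. In the ring-opened C–H form this carbon is alpha to N1, doubly indolyl-benzylic and delta to the carbonyl carbon (O=C3–C3a–C7a–N1–C2–H).
Target ⇐ oxidation of the C3 carbinol ⇐ removal of three tosyl groups ⇐ tris-tosyl indolin-3-ol ⇐ (C2–C3, Norrish–Yang photocyclisation) ortho-formyl N-[bis(1-tosylindol-3-yl)methyl] sulfonanilide.
Photoprecursor ⇐ N-alkylation of N-(2-formylphenyl)tosylamide with bis(1-tosylindol-3-yl)methyl chloride. The parent carbinol ⇐ 1-tosylindol-3-yl Grignard + 1-tosylindole-3-carboxaldehyde.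
Ring order: the benzene ring and both indole rings are bought in. The only ring formed is the five-membered indoline ring, closed in the key step.

Key step: step 7

Remark on the chemistry: the target is achiral. The one stereocentre created by the key step (C3 of the indolin-3-ol) is carried as the racemate and is destroyed by the final oxidation.

**Step 1**
Reactants: 1 indole-3-carboxaldehyde; 2 p-toluenesulfonyl chloride
Product: 3 1-tosylindole-3-carboxaldehyde
Conditions: Et3N, DMAP (cat.), CH2Cl2, 0 °C → rt
Reagents that add atoms: none
Why: N-sulfonylation of the indole nitrogen by DMAP-catalysed sulfonyl transfer; the 3-formyl group acidifies N–H, so a tertiary amine base suffices.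

**Step 2**
Reactants: 4 indole; 2 p-toluenesulfonyl chloride
Product: 6 3-iodo-1-tosylindole, via 3-iodoindole 5 (not isolated)
Conditions: I2, KOH (powdered, excess), DMF, rt; then 2, 0 °C → rt
Reagents that add atoms: iodine, II
Why: Electrophilic aromatic iodination at the nucleophilic C3 of indole, then N-sulfonylation of the potassium indolide in the same pot, which avoids isolating the light-sensitive 3-iodoindole.

**Step 3**
Reactants: 6 3-iodo-1-tosylindole; 3 1-tosylindole-3-carboxaldehyde
Product: 8 bis(1-tosylindol-3-yl)methanol, via 1-tosylindol-3-ylmagnesium chloride 7 (not isolated)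
Conditions: i-PrMgCl·LiCl, THF, −40 °C; then 3, −40 → 0 °C; aq. NH4Cl
Reagents that add atoms: none
Why: Iodine–magnesium exchange gives a C3 Grignard reagent that does not migrate to C2 as the lithio analogue does, and it should add 1,2 to the non-enolisable aldehyde (Grignard addition); the carbinol carbon bears two identical aryl groups, so no stereocentre arises.

**Step 4**
Reactants: 9 2-aminobenzyl alcohol; 2 p-toluenesulfonyl chloride
Product: 10 N-[2-(hydroxymethyl)phenyl]-4-methylbenzenesulfonamide
Conditions: pyridine, CH2Cl2, 0 °C → rt
Reagents that add atoms: none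
Why: Chemoselective N-sulfonylation; the aniline nitrogen is far more nucleophilic towards the sulfonyl chloride than the benzylic hydroxyl at 0 °C in pyridine.

**Step 5**
Reactants: 10 N-[2-(hydroxymethyl)phenyl]-4-methylbenzenesulfonamide
Product: 11 N-(2-formylphenyl)-4-methylbenzenesulfonamide
Conditions: MnO2 (activated, excess), CH2Cl2, rt
Reagents that add atoms: none
Why: MnO2 oxidation of a benzylic alcohol should stop cleanly at the aldehyde and leave the sulfonamide N–H untouched.

**Step 6**
Reactants: 8 bis(1-tosylindol-3-yl)methanol; 11 N-(2-formylphenyl)-4-methylbenzenesulfonamide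
Product: 13 N-[bis(1-tosylindol-3-yl)methyl]-N-(2-formylphenyl)-4-methylbenzenesulfonamide, via bis(1-tosylindol-3-yl)methyl chloride 12 (not isolated)
Conditions: SOCl2, CH2Cl2, 0 °C → rt, evaporate; then 11, Cs2CO3, MeCN, rt → 40 °C
Reagents that add atoms: none
Why: Deoxychlorination of the doubly benzylic carbinol, then SN1-type N-alkylation of the sulfonamide anion (acidified by the ortho-formyl group) by the readily ionised diarylmethyl chloride; the electrophile has no beta-hydrogen, so elimination is impossible, and the carbonate is too weak to deprotonate the new N–CH.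

**Step 7**
Reactants: 13 N-[bis(1-tosylindol-3-yl)methyl]-N-(2-formylphenyl)-4-methylbenzenesulfonamide
Product: 15 racemic 3-hydroxy-1-tosyl-2,2-bis(1-tosylindol-3-yl)indoline, via triplet 1,5-biradical 14 (not isolated)
Conditions: hν (350–365 nm, Pyrex), degassed benzene (0.01 M), rt
Reagents that add atoms: none
Why: n→π* excitation of the aryl aldehyde and intersystem crossing give a triplet whose oxygen abstracts the delta-hydrogen of the N–CH(indolyl)2 group through a seven-membered transition state (1,6-hydrogen transfer), forming the triplet 1,5-biradical 14 (ketyl carbon = future C3, N1-substituted bis-indolylmethyl radical = future C2), which after spin inversion collapses by C2–C3 bond formation. The closest known reaction type is the Norrish–Yang photocyclisation by delta-hydrogen abstraction of ortho-alkoxy and ortho-(N-alkylsulfonamido) aryl aldehydes and ketones to 2,3-dihydrobenzofuran-3-ols and indolin-3-ols. The five-membered indoline ring is closed by radical–radical recombination of the two termini of the 1,5-biradical, so no 5-endo polar addition is needed and the quaternary C2 is made through an early, weakly hindered transition state. C3 is the only new stereocentre; because C2 carries two identical indolyl groups and nothing chiral is present, it should form as the racemate, which is acceptable since step 9 removes it. The step needs delta-abstraction and cyclisation to win over intermolecular hydrogen abstraction, back hydrogen transfer and quenching: the gamma atom is nitrogen and bears no hydrogen, the targeted C–H is the weakest in the molecule (alpha to N1 and doubly benzylic), the N1 sulfonyl group and the N-tosylated indoles remove electron-donor sites, and long-wavelength light at high dilution in degassed solvent leaves the tosylindole chromophores unexcited and suppresses bimolecular pathways.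

**Step 8**
Reactants: 15 racemic 3-hydroxy-1-tosyl-2,2-bis(1-tosylindol-3-yl)indoline
Product: 16 racemic 2,2-bis(1H-indol-3-yl)indolin-3-ol
Conditions: Mg turnings (excess), MeOH/THF, sonication, rt
Reagents that add atoms: none
Why: Single-electron-transfer (dissolving-metal) cleavage of N–S bonds by Mg in MeOH is established for N-sulfonyl indoles and N-aryl sulfonamides; it is run at the carbinol stage because a C3 ketone would be reduced and would lose its alpha C–N bond under these conditions.

**Step 9**
Reactants: 16 racemic 2,2-bis(1H-indol-3-yl)indolin-3-ol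
Product: 17 2,2-bis(3'-indolyl)indoxyl [2,2-bis(1H-indol-3-yl)indolin-3-one]
Conditions: MnO2 (activated, excess), acetone, rt
Reagents that add atoms: none
Why: MnO2 oxidation of a benzylic carbinol activated by the ortho-amino donor (as with 2-aminobenzyl alcohols) should give the stable push–pull indoxyl; C2 is quaternary, so neither dehydration nor dehydrogenation to an indole can compete, and the stereocentre disappears.

**Compound list**
1 | indole-3-carboxaldehyde | O=Cc1c[nH]c2ccccc12 | starting material
2 | p-toluenesulfonyl chloride | Cc1ccc(cc1)S(Cl)(=O)=O | starting material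
3 | 1-tosylindole-3-carboxaldehyde | O=Cc1cn(S(=O)(=O)c2ccc(C)cc2)c2ccccc12 | intermediate
4 | indole | c1ccc2[nH]ccc2c1 | starting material
5 | 3-iodoindole (formed in the flask, not isolated) | Ic1c[nH]c2ccccc12 | intermediate
6 | 3-iodo-1-tosylindole | Ic1cn(S(=O)(=O)c2ccc(C)cc2)c2ccccc12 | intermediate
7 | 1-tosylindol-3-ylmagnesium chloride (formed in the flask, not isolated) | Cl[Mg]c1cn(S(=O)(=O)c2ccc(C)cc2)c2ccccc12 | intermediate
8 | bis(1-tosylindol-3-yl)methanol | OC(c1cn(S(=O)(=O)c2ccc(C)cc2)c2ccccc12)c1cn(S(=O)(=O)c2ccc(C)cc2)c2ccccc12 | intermediate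
9 | 2-aminobenzyl alcohol | Nc1ccccc1CO | starting material
10 | N-[2-(hydroxymethyl)phenyl]-4-methylbenzenesulfonamide | OCc1ccccc1NS(=O)(=O)c1ccc(C)cc1 | intermediate
11 | N-(2-formylphenyl)-4-methylbenzenesulfonamide | O=Cc1ccccc1NS(=O)(=O)c1ccc(C)cc1 | intermediate
12 | bis(1-tosylindol-3-yl)methyl chloride (crude, not isolated) | ClC(c1cn(S(=O)(=O)c2ccc(C)cc2)c2ccccc12)c1cn(S(=O)(=O)c2ccc(C)cc2)c2ccccc12 | intermediate
13 | N-[bis(1-tosylindol-3-yl)methyl]-N-(2-formylphenyl)-4-methylbenzenesulfonamide | O=Cc1ccccc1N(S(=O)(=O)c1ccc(C)cc1)C(c1cn(S(=O)(=O)c2ccc(C)cc2)c2ccccc12)c1cn(S(=O)(=O)c2ccc(C)cc2)c2ccccc12 | intermediate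
14 | triplet 1,5-biradical (ketyl carbon and N-substituted bis(1-tosylindol-3-yl)methyl radical; transient, not isolated) | O[CH]c1ccccc1N(S(=O)(=O)c1ccc(C)cc1)[C](c1cn(S(=O)(=O)c2ccc(C)cc2)c2ccccc12)c1cn(S(=O)(=O)c2ccc(C)cc2)c2ccccc12 | intermediate
15 | racemic 3-hydroxy-1-tosyl-2,2-bis(1-tosylindol-3-yl)indoline | OC1c2ccccc2N(S(=O)(=O)c2ccc(C)cc2)C1(c1cn(S(=O)(=O)c2ccc(C)cc2)c2ccccc12)c1cn(S(=O)(=O)c2ccc(C)cc2)c2ccccc12 | intermediate
16 | racemic 2,2-bis(1H-indol-3-yl)indolin-3-ol | OC1c2ccccc2NC1(c1c[nH]c2ccccc12)c1c[nH]c2ccccc12 | intermediate
17 | 2,2-bis(3'-indolyl)indoxyl (achiral) | O=C1c2ccccc2NC1(c1c[nH]c2ccccc12)c1c[nH]c2ccccc12 | target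

**Step count**
Total: 9 steps. Longest linear sequence: 6 steps (steps 2, 3, 6, 7, 8, 9; the branches through steps 1 and 4–5 are equally long).

**Steps most likely to fail**

Step 7 (photocyclisation). The excited aldehyde may be deactivated before the seven-membered hydrogen transfer, by triplet energy transfer to or charge-transfer quenching by the neighbouring tosylindole chromophores. The biradical may also return to starting material by back hydrogen transfer, so that conversion stalls and bimolecular aldehyde photoreduction takes over. Fallback, from 13 back to 15: a polar closure of the same bond. Treatment of 13 with KOtBu in THF at −78 → −40 °C should deprotonate the N–CH(indolyl)2 carbon, which is acidified by the sulfonamide and two electron-poor tosylindolyl groups. The carbanion should add 5-exo-trig to the ortho-formyl group, an intramolecular aldol-type addition known for N-benzyl-N-sulfonyl-2-aminobenzaldehydes. This gives potassium 1-tosyl-2,2-bis(1-tosylindol-3-yl)indolin-3-olate F1, and a cold acetic acid quench returns the route to 15. The low temperature is chosen so that addition to the adjacent aldehyde outruns loss of sulfinate from nitrogen.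

Step 6 (hindered N-alkylation). Capture of the crowded diarylmethyl chloride by the weakly nucleophilic, formyl-stabilised sulfonamide anion may be slower than return of the chloride to the carbinol or its ether by adventitious water. Fallback, from 10 and 8 back to 13: an acid-catalysed dehydrative substitution with a formyl-free nucleophile, with the aldehyde installed afterwards. Silylation of 10 (TBDPSCl, imidazole, DMF) should give N-[2-({[tert-butyl(diphenyl)silyl]oxy}methyl)phenyl]-4-methylbenzenesulfonamide F2. Substitution of carbinol 8 by F2 under Bi(OTf)3 catalysis (CH2Cl2, 4 Å molecular sieves, rt; SN1 via the bis-indolylmethyl cation) should give N-[bis(1-tosylindol-3-yl)methyl]-N-[2-({[tert-butyl(diphenyl)silyl]oxy}methyl)phenyl]-4-methylbenzenesulfonamide F3. Desilylation with HF·pyridine in THF should give N-[bis(1-tosylindol-3-yl)methyl]-N-[2-(hydroxymethyl)phenyl]-4-methylbenzenesulfonamide F4, and MnO2 in CH2Cl2 should oxidise F4 to 13.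

Step 8 (global detosylation). Electron-transfer cleavage may stall at the N1 sulfonamide next to the quaternary carbon while the indole sulfonamides cleave, leaving mixtures of partly sulfonylated material. Fallback, from 15 back to 16: the cleavages are separated by mechanism. Cs2CO3 in MeOH/THF at rt should remove only the two indole tosyl groups by nucleophilic attack of methoxide at sulfur, giving racemic 2,2-bis(1H-indol-3-yl)-1-tosylindolin-3-ol F5. The single remaining N-aryl sulfonamide is then cleaved with NaC10H8 (sodium naphthalenide, excess) in THF at −78 °C, returning to 16.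

**Further compounds**
F1 | step 7 | potassium 1-tosyl-2,2-bis(1-tosylindol-3-yl)indolin-3-olate (racemic) | [K+].[O-]C1c2ccccc2N(S(=O)(=O)c2ccc(C)cc2)C1(c1cn(S(=O)(=O)c2ccc(C)cc2)c2ccccc12)c1cn(S(=O)(=O)c2ccc(C)cc2)c2ccccc12
F2 | step 6 | N-[2-({[tert-butyl(diphenyl)silyl]oxy}methyl)phenyl]-4-methylbenzenesulfonamide | CC(C)(C)[Si](OCc1ccccc1NS(=O)(=O)c1ccc(C)cc1)(c1ccccc1)c1ccccc1
F3 | step 6 | N-[bis(1-tosylindol-3-yl)methyl]-N-[2-({[tert-butyl(diphenyl)silyl]oxy}methyl)phenyl]-4-methylbenzenesulfonamide | CC(C)(C)[Si](OCc1ccccc1N(S(=O)(=O)c1ccc(C)cc1)C(c1cn(S(=O)(=O)c2ccc(C)cc2)c2ccccc12)c1cn(S(=O)(=O)c2ccc(C)cc2)c2ccccc12)(c1ccccc1)c1ccccc1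
F4 | step 6 | N-[bis(1-tosylindol-3-yl)methyl]-N-[2-(hydroxymethyl)phenyl]-4-methylbenzenesulfonamide | OCc1ccccc1N(S(=O)(=O)c1ccc(C)cc1)C(c1cn(S(=O)(=O)c2ccc(C)cc2)c2ccccc12)c1cn(S(=O)(=O)c2ccc(C)cc2)c2ccccc12
F5 | step 8 | racemic 2,2-bis(1H-indol-3-yl)-1-tosylindolin-3-ol | OC1c2ccccc2N(S(=O)(=O)c2ccc(C)cc2)C1(c1c[nH]c2ccccc12)c1c[nH]c2ccccc12
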